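## Structural features

The target 28 is an acylphloroglucinol without any stereocentre. Its fully substituted benzene ring B carries a 2-methylpropanoyl group at C1, hydroxyl groups at C2, C4 and C6, and at C3 and C5 one CH2 group each, which links ring B to C3 of a 6-ethyl-4-hydroxy-5-methyl-2H-pyran-2-one (rings A and C, identical). A mirror plane through C1 and C4 makes the two arms equivalent, so a dimerising construction is possible; no stereocentres stand next to each other, and the only ones that appear on the way are temporary centres handled as racemates or diastereomer mixtures. The fragile elements are the five acidic OH groups (two vinylogous acids, three phenols), the easily oxidised ring B, the pyrone lactones (opened by hard nucleophiles), and the two ArCH2–pyrone bridges, which in the free polyphenol can ionise under strong acid or base and scramble the arms. The real difficulty is ring B: six contiguous substituents of three kinds in a strict oxygen/carbon alternation, too crowded for dependable late substitution at the flanked positions. The key step uses the fact that C2(O)–C3–C4(O)–C5, with identical CH2–pyrone arms on C3 and C5, is the carbon skeleton of the head-to-tail dimer of one monosubstituted ketene (a 2,4-disubstituted 3-alkoxycyclobutenone), while C1–C6(O) is an alkoxyalkyne that carries the acyl carbon as a protected carbinol. A thermal benzannulation of these two units forms C1–C2 and C5–C6, closes ring B and fixes all six substituents by connectivity alone.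

## Logic of the disconnections

28 ⇒ 27. Three O–CH3 bonds and one O–CH2CH3 bond are formed in the retrosynthetic direction: the two pyrone 4-hydroxyls and the C4 hydroxyl of ring B are masked as methyl ethers, the C6 hydroxyl as an ethyl ether, and the C2 hydroxyl stays free. The reason is that five acidic OH groups would quench every ketene and organometallic species used earlier, and the free polyphenol is the form in which the CH2 bridges are most labile. The gain is a neutral, chromatographable 27. The demand is a single Lewis-acid ether cleavage that removes two vinylogous-ester methyl groups, a doubly flanked aryl methyl group and an aryl ethyl group without ionising the bridges.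

27 ⇒ 26 ⇒ 25. No skeletal bond is cut; the C1 ketone is traced to a secondary alcohol and then to its silyl ether. A carbonyl group on the alkyne of the key step would invert the polarisation on which the regiochemistry rests, whereas a silyloxy-bearing sp3 carbon keeps the alkyne electron-rich and keeps an OH away from the ketenes. The gain is that the acyl carbon becomes the carbonyl carbon of 17. The demand is desilylation and oxidation beside a free, electron-rich phenol without ionising the benzylic C–O bond; the carbinol configuration is irrelevant because it is oxidised.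

25 ⇒ 15 + 20 (through 24, 23, 22 and 21). The bonds cut are C1–C2 and C5–C6 of ring B; C2–C3 is broken and re-formed inside the cascade. The atom mapping holds: the carbonyl carbon of 15 becomes C2 (the phenol), its ring CH becomes C3, its methoxy carbon C4 and its other sp2 carbon C5, while the alkyne carbons of 20 become C1 (carbinol arm) and C6 (ethoxy). The gain is that a hexasubstituted benzene is reduced to a symmetrical four-membered ring and a two-step alkyne, with one orientational choice only. The demand is threefold: 15 must open below the temperature at which 20 loses ethene, the ketene must bond through its carbonyl carbon to the alkyne carbon remote from oxygen, and a crowded triene must still cyclise.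

15 ⇒ 14 ⇒ 13 ⇒ 2 × 12 ⇒ 11 ⇒ 10. The enol O–CH3 bond is cut first, then the two ring C–C bonds that each join the carbonyl carbon of one molecule of 12 to the α-carbon of the other, so two molecules of 10 supply the four-membered ring. Because 14 is symmetrical, its two enol oxygens are equivalent and O-methylation can give only one constitution. The gain is the whole C2–C5 segment of ring B with both arms from a single acid. The demand is head-to-tail C–C dimerisation: monosubstituted ketenes made with excess tertiary amine dimerise instead through oxygen to the β-lactone dimer, so the amine must be added slowly to excess 11. Under those conditions the cyclobutane-1,3-dione is formed and caught as enol ester 13; its cleavage to 14 costs a third molecule of 11 per ring.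

10 ⇒ 9 ⇒ 6 + 8 (8 from 7). The bond cut is C3(pyrone)–CH2. The three-carbon acid arm is brought in intact by an sp2–sp3 cross-coupling. A chloromethylation and malonate homologation of 5 would reach 10 in the same number of steps but generates a carcinogenic halo ether as by-product, and direct C-alkylation of 4 is unreliable. The demand is oxidative addition at an electron-rich, doubly flanked C–Br bond, and an ester that is unmasked without base (hence tert-butyl), since the lactone tolerates saponification poorly.

6 ⇒ 5 ⇒ 4. The C3–Br bond and the O–CH3 bond are cut. C3 is the only free ring position and the nucleophilic carbon of the enol ether, so halogenation has no regiochemical alternative. The demand is O- rather than C-methylation of 4 and ionic rather than radical bromination.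

4 ⇒ 2 + 3, and 2 ⇒ 1. The bonds cut are C4–C5 and O1–C2 of the pyrone. The three-carbon unit C2–C3–C4 is the bis-electrophile 3, and the unit O1–C6–C5 with ethyl and methyl is the symmetrical ketone 1, used as its silyl enol ether 2 for a clean C-acylation. The gain is a fully substituted heterocycle from two bulk chemicals. The demand is strictly anhydrous, base-free conditions.

20 ⇒ 19 ⇒ 16 + 17 (through 18). The bond cut is C(sp)–C(carbinol), then the O–Si bond. The demand is that 19 never meets acid, which would rearrange the ynol ether.

## Other disconnections considered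

Alternative 1: The cut is the C3–C4 bond of each pyrone, leading to the open-chain tetraester A1, in which a trimethylated ring B with the ketone in place carries two propanoate arms esterified through the secondary hydroxyl of an aldol-type β-hydroxy ester unit. In the forward step LiN(SiMe3)2 at low temperature would deprotonate the CH2 next to each acyloxy carbonyl, and each enolate would attack the neighbouring methyl ester (Dieckmann condensation, 6-exo-trig) to give the bis(4-hydroxy-5,6-dihydropyran-2-one) A2.
- In favour: this ring closure is a well-tested way to such lactones, both rings close in one flask, and ring B is bought rather than built. The risk of step 11 is therefore absent, and on this point the alternative is the better plan.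
- Against: A2 is at the wrong oxidation level. Each lactone must be dehydrogenated across C5–C6, two tertiary sp3 carbons, late and twice, and mild methods for this are scarce. Four stereocentres are made only to be erased. The enolate on the methyl ester side can expel the β-acyloxy group (E1cB) and sever the arm. The two propanoate arms must still be attached at the flanked positions of ring B.
- Comparison: structurally the heterocycles are finished last on a complete ring B, the reverse of the chosen plan. Mechanistically it is ionic and stepwise with a late redox correction, against a reagent-free pericyclic cascade that delivers the right oxidation level directly. In step economy the two plans are about equal.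

Alternative 2: The cut is the two C(ring B)–CH2 bonds, leading to dibromide A3 and two equivalents of the pyronylmethylzinc chloride A5, made from the chloromethylpyrone A4 (itself from 5). In the forward step Pd(OAc)2 with 2-dicyclohexylphosphino-2',6'-dimethoxybiphenyl would couple A5 twice with A3 (Negishi coupling) to give A6, the pentamethyl ether of 28.
- In favour: it is the most convergent plan; ring B comes from a cheap aromatic ether; the ligand was designed for di-ortho-substituted aryl halides; benzylic-type zinc reagents transmetalate readily; A6 is one ether cleavage from 28.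
- Against: each C–Br bond of A3 is flanked by two methoxy groups on an electron-rich ring, so oxidative addition is slow, reduction of the C–Br bond competes, and the second coupling is harder than the first. A4 is classically reached by chloromethylation, with the carcinogenic halo ether that such conditions generate, and A5 is prone to homocoupling. The closing five-fold ether cleavage has the liabilities of step 14.
- Comparison: structurally ring B is bought and only decorated. Mechanistically a catalytic two-electron cycle must act twice at the most hindered positions, where the chosen plan needs no catalyst and fixes positions by connectivity. In step economy Alternative 2 is clearly better (about seven steps in the longest line against twelve), and in the end-game it is the equal of the chosen plan. The chosen plan is preferable only in avoiding the doubly hindered coupling and the halomethylation.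

Alternative 3: The cut is the C4–C5 and O1–C2 bonds of both pyrones, four bonds in all, leading to the bis(malonyl dichloride) A7 and two molecules of 1. In the forward step A7 is heated with 1, so that C-acylation of the ketone enol and lactonisation occur on both arms and give A8.
- In favour: both heterocycles are made last from the cheapest component, and the pyrone hydroxyls emerge free, so only three aryl methyl ethers remain. In protecting-group economy it is better than the chosen plan.
- Against: A7 is a tetra-acyl chloride with two acidic malonyl C–H bonds, a ketone and three aryl ethers. Such monosubstituted malonyl dichlorides readily lose HCl to ketenes and are hard to purify, and the parent tetra-acid decarboxylates. A free ketone is a poorer partner than its silyl enol ether (compare steps 1 and 2), the condensation must succeed twice under HCl evolution, and the isobutyryl ketone of A7 is itself enolisable.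
- Comparison: structurally it uses the same twofold symmetry as the chosen plan, but at the periphery instead of in ring B. Mechanistically it is two acid-generating acyl substitutions per ring against a neutral thermolysis. In step economy it is roughly equal on paper, but everything rests on one intermediate that is hard to make and handle.

Key step: step 11

Remark: Pyr stands for the 6-ethyl-4-methoxy-5-methyl-2-oxo-2H-pyran-3-yl group.

Remark (assumption): 13–15, 19, 20, 23, 25 and 26 each hold one uncontrolled stereocentre and are taken as racemates (SMILES show one enantiomer where a centre is drawn); 22 and 24 hold two and are diastereomer mixtures. All these centres vanish before 28.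

Remark (design): the three-carbon arm is installed by cross-coupling instead of chloromethylation and malonate homologation. The four-membered ring is assembled from two molecules of acid 10, with a third consumed as the acylating agent, and the amine is the limiting component so that the cyclobutane-1,3-dione forms and not the β-lactone dimer.

## Route

Step 1
Reactants: 1 pentan-3-one
Product: 2 (Z)-trimethyl(pent-2-en-3-yloxy)silane (Z isomer drawn; any E isomer reacts the same way)
Conditions: TMSOTf, Et3N, Et2O, 0 °C → rt
Reagents that add atoms: trimethylsilyl trifluoromethanesulfonate, C[Si](C)(C)OS(=O)(=O)C(F)(F)F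
Why: Soft enolisation by O-silylation and deprotonation gives the silyl enol ether; 1 is symmetrical, so only one regioisomer is possible, and the double-bond geometry is lost in step 2.

Step 2
Reactants: 2 (Z)-trimethyl(pent-2-en-3-yloxy)silane, 3 malonyl dichloride
Product: 4 6-ethyl-4-hydroxy-5-methyl-2H-pyran-2-one
Conditions: Et2O, −78 °C → rt
Reagents that add atoms: none
Why: The enol ether carbon is acylated by one acyl chloride group and the ketone oxygen then closes on the second (two acyl substitutions, the second 6-exo-trig), with loss of Me3SiCl and HCl; enolisation gives the aromatic 4-hydroxy-2-pyrone. This is the established malonyl dichloride route to 6-substituted 4-hydroxy-2-pyrones.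

Step 3
Reactants: 4 6-ethyl-4-hydroxy-5-methyl-2H-pyran-2-one
Product: 5 6-ethyl-4-methoxy-5-methyl-2H-pyran-2-one
Conditions: Me2SO4, K2CO3, acetone, reflux
Reagents that add atoms: dimethyl sulfate, COS(=O)(=O)OC
Why: Williamson-type O-alkylation of the ambident pyronolate with a hard methylating agent should occur mainly at the 4-oxygen; alkylation at the ring carbonyl oxygen is the minor pathway and its product is separable.

Step 4
Reactants: 5 6-ethyl-4-methoxy-5-methyl-2H-pyran-2-one
Product: 6 3-bromo-6-ethyl-4-methoxy-5-methyl-2H-pyran-2-one
Conditions: NBS, MeCN, rt, dark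
Reagents that add atoms: N-bromosuccinimide, O=C1CCC(=O)N1Br
Why: Electrophilic bromination occurs at C3, the only unsubstituted ring carbon and the nucleophilic β-carbon of the enol ether; ionic conditions in the dark suppress radical bromination of the alkyl side chains.

Step 5
Reactants: 6 3-bromo-6-ethyl-4-methoxy-5-methyl-2H-pyran-2-one, 7 tert-butyl 3-bromopropanoate
Product: 9 tert-butyl 3-(Pyr)propanoate, via alkylzinc bromide 8 (not isolated)
Conditions: 7, Zn dust, LiCl, I2 (cat.), THF, 40 °C; then 6, Pd(OAc)2 (3 mol %), 2-dicyclohexylphosphino-2',6'-dimethoxybiphenyl (6 mol %), THF, 50 °C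
Reagents that add atoms: none
Why: Negishi coupling: zinc inserts into the C–Br bond of 7 to give the ester-bearing alkylzinc 8, which transmetalates to the organopalladium bromide formed by oxidative addition of the C3–Br bond of 6 to zerovalent palladium. The bulky biarylphosphine favours reductive elimination over β-hydride elimination, and alkylzinc halides attack neither the lactone nor the ester.

Step 6
Reactants: 9 tert-butyl 3-(Pyr)propanoate
Product: 10 3-(Pyr)propanoic acid
Conditions: TFA, CH2Cl2, 0 °C → rt
Reagents that add atoms: none
Why: Acid-catalysed cleavage of the tert-butyl ester with loss of isobutene (E1); the 4-methoxy-2-pyrone is stable to anhydrous acid, whereas saponification would endanger the lactone.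

Step 7
Reactants: 10 3-(Pyr)propanoic acid (two molecules build the ring)
Product: 14 3-hydroxy-2,4-bis[(Pyr)methyl]cyclobut-2-en-1-one (enol form of the cyclobutane-1,3-dione; racemate), via acid chloride 11 (not isolated), via ketene 12 (not isolated), via enol ester 13 (not isolated)
Conditions: (COCl)2, DMF (cat.), CH2Cl2, 0 °C → rt, evaporation; Et3N (1.0 equiv, added over 6 h), CH2Cl2, rt; then MeOH, Et3N, DMAP (cat.), rt; extraction into aq. NaHCO3, acidification
Reagents that add atoms: 3-(Pyr)propanoic acid (a second molecule of the same acid), CCc1oc(=O)c(CCC(=O)O)c(OC)c1C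
Why: Oxalyl chloride converts 10 into acid chloride 11, and Et3N dehydrochlorinates 11 to ketene 12; two molecules of 12 join head-to-tail (ketene dimerisation), each carbonyl carbon bonding to the α-carbon of the other, so both halves of the ring come from 10. With the amine added slowly to an excess of 11, simple alkylketenes are known to give the cyclobutane-1,3-dione, whose acidic enol is O-acylated in the flask by a third molecule of 11 to enol ester 13. Methanolysis of this vinylogous anhydride releases 14, which is separated from the neutral methyl ester by extraction into aqueous NaHCO3.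

Step 8
Reactants: 14 3-hydroxy-2,4-bis[(Pyr)methyl]cyclobut-2-en-1-one
Product: 15 3-methoxy-2,4-bis[(Pyr)methyl]cyclobut-2-en-1-one (racemate)
Conditions: Me2SO4, K2CO3, acetone, rt
Reagents that add atoms: dimethyl sulfate, COS(=O)(=O)OC
Why: Williamson-type O-methylation of the vinylogous acid; the two enol oxygens of the symmetrical dione are equivalent, so a single constitution results. C-Methylation would create a quaternary centre in the strained ring and is disfavoured with the hard sulfate.

Step 9
Reactants: 16 ethoxyacetylene, 17 isobutyraldehyde
Product: 19 1-ethoxy-4-methylpent-1-yn-3-ol (racemate), via lithium ethoxyacetylide 18 (not isolated)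
Conditions: n-BuLi, THF, −78 °C; 17, −78 → 0 °C; H2O
Reagents that add atoms: none
Why: Deprotonation of the terminal alkyne gives acetylide 18, which adds to the aldehyde carbonyl (1,2-addition) without facial control, giving the racemic propargylic alcohol. The neutral to basic work-up avoids the acid-catalysed Meyer–Schuster rearrangement of the ynol ether.

Step 10
Reactants: 19 1-ethoxy-4-methylpent-1-yn-3-ol
Product: 20 tert-butyl[(1-ethoxy-4-methylpent-1-yn-3-yl)oxy]dimethylsilane (racemate)
Conditions: TBSCl, imidazole, DMF, 0 °C → rt
Reagents that add atoms: tert-butyldimethylsilyl chloride, CC(C)(C)[Si](C)(C)Cl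
Why: Imidazole-promoted silylation of the secondary alcohol; the basic medium suits the acid-sensitive ynol ether, and the silyl ether masks the OH that would otherwise add to the ketenes of step 11.

Step 11
Reactants: 15 3-methoxy-2,4-bis[(Pyr)methyl]cyclobut-2-en-1-one, 20 tert-butyl[(1-ethoxy-4-methylpent-1-yn-3-yl)oxy]dimethylsilane
Product: 25 2-[1-{[tert-butyl(dimethyl)silyl]oxy}-2-methylpropyl]-3-ethoxy-5-methoxy-4,6-bis[(Pyr)methyl]phenol (racemate), via vinylketene 21 (not isolated), via vinylcyclobutenone 22 (not isolated), via dienylketene 23 (not isolated), via cyclohexadienone 24 (not isolated)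
Conditions: 20 (2.5 equiv), PhMe (degassed), 85 → 100 °C, sealed tube, Ar
Reagents that add atoms: none
Why: Danheiser benzannulation. Heating opens 15 by four-electron conrotatory electrocyclic cleavage of the bond between its carbonyl carbon and its ring CH to vinylketene 21; the ketene C=C bond then adds ynol ether 20 in a regioselective [2+2] cycloaddition to give 4-vinylcyclobutenone 22, which opens in a second four-electron electrocyclic step to dienylketene 23. Ring B closes by six-electron disrotatory electrocyclisation of 23 (ketene carbon onto the terminal CH), and cyclohexadienone 24 tautomerises irreversibly to phenol 25. The closest known reactions are the benzannulation of cyclobutenones with 1-alkoxyalkynes and the formation of 3,5-dialkoxyphenols from 3-alkoxycyclobutenones and alkoxyacetylenes. No new stereocentre survives: the ring CH of 15 becomes aromatic, and the carbinol centre of 20 is carried through unchanged and oxidised later. The selectivity needed is the orientation of the [2+2] step, which the polarisation of 20 secures: its carbon remote from oxygen is the nucleophilic one and bonds to the ketene carbonyl carbon, so the carbinol arm ends between the new phenol and the ethoxy group. The productive geometry of 23 does not rest on torquoselectivity, because an unproductive opening of 22 is reversible. The temperature is kept near 100 °C or below so that 20 does not lose ethene by retro-ene fragmentation, and 20 is used in excess so that 25 is not acylated by 21.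

Step 12
Reactants: 25 2-[1-{[tert-butyl(dimethyl)silyl]oxy}-2-methylpropyl]-3-ethoxy-5-methoxy-4,6-bis[(Pyr)methyl]phenol
Product: 26 3-ethoxy-2-(1-hydroxy-2-methylpropyl)-5-methoxy-4,6-bis[(Pyr)methyl]phenol (racemate)
Conditions: TBAF, AcOH, THF, 0 → 40 °C
Reagents that add atoms: none
Why: Fluoride attacks silicon and the strong Si–F bond drives Si–O cleavage; acetic acid buffers the medium so that no phenoxide forms and the electron-rich benzylic C–O bond is not ionised.

Step 13
Reactants: 26 3-ethoxy-2-(1-hydroxy-2-methylpropyl)-5-methoxy-4,6-bis[(Pyr)methyl]phenol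
Product: 27 1-{2-ethoxy-6-hydroxy-4-methoxy-3,5-bis[(Pyr)methyl]phenyl}-2-methylpropan-1-one
Conditions: MnO2 (activated, excess), CH2Cl2, rt
Reagents that add atoms: none
Why: Activated MnO2 oxidises benzylic alcohols selectively under neutral heterogeneous conditions, which avoids ionisation of 26 to an ortho-quinone methide. The aryl ketone formed is stabilised by a hydrogen bond to the ortho phenol.

Step 14
Reactants: 27 1-{2-ethoxy-6-hydroxy-4-methoxy-3,5-bis[(Pyr)methyl]phenyl}-2-methylpropan-1-one
Product: 28 3,3'-{[2,4,6-trihydroxy-5-(2-methylpropanoyl)-1,3-phenylene]bis(methylene)}bis(6-ethyl-4-hydroxy-5-methyl-2H-pyran-2-one)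
Conditions: BBr3 (10 equiv), CH2Cl2, −78 °C → rt; H2O
Reagents that add atoms: none
Why: BBr3 complexes the ether and carbonyl oxygens and bromide removes each alkyl group by SN2. The ethyl ether is activated by chelation to the ortho ketone and the two pyrone ethers are vinylogous methyl esters, so all four ethers should be cleaved at or below room temperature; hydrolysis of the borates on work-up liberates 28.

## Compound list

1 | pentan-3-one | CCC(=O)CC | starting material
2 | (Z)-trimethyl(pent-2-en-3-yloxy)silane | C/C=C(\O[Si](C)(C)C)CC | intermediate
3 | malonyl dichloride | O=C(Cl)CC(=O)Cl | starting material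
4 | 6-ethyl-4-hydroxy-5-methyl-2H-pyran-2-one | CCc1oc(=O)cc(O)c1C | intermediate
5 | 6-ethyl-4-methoxy-5-methyl-2H-pyran-2-one | CCc1oc(=O)cc(OC)c1C | intermediate
6 | 3-bromo-6-ethyl-4-methoxy-5-methyl-2H-pyran-2-one | CCc1oc(=O)c(Br)c(OC)c1C | intermediate
7 | tert-butyl 3-bromopropanoate | CC(C)(C)OC(=O)CCBr | starting material
8 | (3-tert-butoxy-3-oxopropyl)zinc bromide | CC(C)(C)OC(=O)CC[Zn]Br | intermediate
9 | tert-butyl 3-(6-ethyl-4-methoxy-5-methyl-2-oxo-2H-pyran-3-yl)propanoate | CCc1oc(=O)c(CCC(=O)OC(C)(C)C)c(OC)c1C | intermediate
10 | 3-(6-ethyl-4-methoxy-5-methyl-2-oxo-2H-pyran-3-yl)propanoic acid | CCc1oc(=O)c(CCC(=O)O)c(OC)c1C | intermediate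
11 | 3-(6-ethyl-4-methoxy-5-methyl-2-oxo-2H-pyran-3-yl)propanoyl chloride | CCc1oc(=O)c(CCC(=O)Cl)c(OC)c1C | intermediate
12 | 6-ethyl-4-methoxy-5-methyl-3-(3-oxoprop-2-en-1-yl)-2H-pyran-2-one (the monosubstituted ketene) | CCc1oc(=O)c(CC=C=O)c(OC)c1C | intermediate
13 | 2,4-bis[(Pyr)methyl]-3-oxocyclobut-1-en-1-yl 3-(Pyr)propanoate (enol ester of 14, racemate) | O=C(CCc1c(OC)c(C)c(CC)oc1=O)OC1=C(Cc2c(OC)c(C)c(CC)oc2=O)C(=O)[C@@H]1Cc1c(OC)c(C)c(CC)oc1=O | intermediate
14 | 3-hydroxy-2,4-bis[(Pyr)methyl]cyclobut-2-en-1-one (racemate) | OC1=C(Cc2c(OC)c(C)c(CC)oc2=O)C(=O)[C@@H]1Cc1c(OC)c(C)c(CC)oc1=O | intermediate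
15 | 3-methoxy-2,4-bis[(Pyr)methyl]cyclobut-2-en-1-one (racemate) | COC1=C(Cc2c(OC)c(C)c(CC)oc2=O)C(=O)[C@@H]1Cc1c(OC)c(C)c(CC)oc1=O | intermediate
16 | ethoxyacetylene | CCOC#C | starting material
17 | isobutyraldehyde | CC(C)C=O | starting material
18 | lithium ethoxyacetylide | CCOC#C[Li] | intermediate
19 | 1-ethoxy-4-methylpent-1-yn-3-ol (racemate) | CCOC#C[C@H](O)C(C)C | intermediate
20 | tert-butyl[(1-ethoxy-4-methylpent-1-yn-3-yl)oxy]dimethylsilane (racemate) | CCOC#C[C@H](O[Si](C)(C)C(C)(C)C)C(C)C | intermediate
21 | (3Z)-3-methoxy-5-(Pyr)-2-[(Pyr)methyl]penta-1,3-dien-1-one (vinylketene) | O=C=C(Cc1c(OC)c(C)c(CC)oc1=O)/C(OC)=C/Cc1c(OC)c(C)c(CC)oc1=O | intermediate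
22 | 2-[1-{[tert-butyl(dimethyl)silyl]oxy}-2-methylpropyl]-3-ethoxy-4-[(1Z)-1-methoxy-3-(Pyr)prop-1-en-1-yl]-4-[(Pyr)methyl]cyclobut-2-en-1-one (diastereomer mixture) | O=C1C(C(O[Si](C)(C)C(C)(C)C)C(C)C)=C(OCC)C1(Cc2c(OC)c(C)c(CC)oc2=O)/C(OC)=C/Cc3c(OC)c(C)c(CC)oc3=O | intermediate
23 | (3E,5Z)-2-[1-{[tert-butyl(dimethyl)silyl]oxy}-2-methylpropyl]-3-ethoxy-5-methoxy-7-(Pyr)-4-[(Pyr)methyl]hepta-1,3,5-trien-1-one (dienylketene, racemate) | O=C=C(C(O[Si](C)(C)C(C)(C)C)C(C)C)/C(OCC)=C(/Cc2c(OC)c(C)c(CC)oc2=O)\C(OC)=C\Cc3c(OC)c(C)c(CC)oc3=O | intermediate
24 | 2-[1-{[tert-butyl(dimethyl)silyl]oxy}-2-methylpropyl]-3-ethoxy-5-methoxy-4,6-bis[(Pyr)methyl]cyclohexa-2,4-dien-1-one (diastereomer mixture) | O=C1C(C(O[Si](C)(C)C(C)(C)C)C(C)C)=C(OCC)C(Cc2c(OC)c(C)c(CC)oc2=O)=C(OC)C1Cc3c(OC)c(C)c(CC)oc3=O | intermediate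
25 | 2-[1-{[tert-butyl(dimethyl)silyl]oxy}-2-methylpropyl]-3-ethoxy-5-methoxy-4,6-bis[(Pyr)methyl]phenol (racemate) | CC(C)[C@@H](O[Si](C)(C)C(C)(C)C)c1c(O)c(Cc2c(OC)c(C)c(CC)oc2=O)c(OC)c(Cc2c(OC)c(C)c(CC)oc2=O)c1OCC | intermediate
26 | 3-ethoxy-2-(1-hydroxy-2-methylpropyl)-5-methoxy-4,6-bis[(Pyr)methyl]phenol (racemate) | CC(C)[C@@H](O)c1c(O)c(Cc2c(OC)c(C)c(CC)oc2=O)c(OC)c(Cc2c(OC)c(C)c(CC)oc2=O)c1OCC | intermediate
27 | 1-{2-ethoxy-6-hydroxy-4-methoxy-3,5-bis[(Pyr)methyl]phenyl}-2-methylpropan-1-one | CC(C)C(=O)c1c(O)c(Cc2c(OC)c(C)c(CC)oc2=O)c(OC)c(Cc2c(OC)c(C)c(CC)oc2=O)c1OCC | intermediate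
28 | 3,3'-{[2,4,6-trihydroxy-5-(2-methylpropanoyl)-1,3-phenylene]bis(methylene)}bis(6-ethyl-4-hydroxy-5-methyl-2H-pyran-2-one) | CCc1oc(=O)c(Cc2c(O)c(Cc3c(O)c(C)c(CC)oc3=O)c(O)c(C(=O)C(C)C)c2O)c(O)c1C | target

## Step count and least certain steps

Total: 14 steps. Longest linear sequence: 12 steps (steps 1–8 and 11–14, from 1); the ynol ether branch (steps 9 and 10) has two steps.

Step 11 (key step). The most likely failures are these. The donor-stabilised cyclobutenone may open too slowly, so that the ynol ether decays by retro-ene loss of ethene before it is captured. The [2+2] addition of a disubstituted ketene to a branched alkyne may be blocked sterically. Silanol may be lost thermally from the ortho-hydroxybenzyl silyl ether of the product. A first adjustment would be photochemical opening at room temperature. The fallback abandons the construction of ring B and uses a Mannich-type double alkylation of a bought ring B. It sets out from 4: with dimethylmethylideneammonium iodide in MeCN, 4 should give the Mannich base 3-[(dimethylamino)methyl]-6-ethyl-4-hydroxy-5-methyl-2H-pyran-2-one F1. Heating F1 (2.2 equiv) with commercial 2-methyl-1-(2,4,6-trihydroxyphenyl)propan-1-one F2 in dioxane expels dimethylamine, and the two free ring positions of F2 add to the methide so released, a known way of joining such pyrones to acylphloroglucinols. The fallback comes back to the route at 28.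

Step 7. The most likely failures are dimerisation in the wrong sense (C–O in place of C–C bond formation, the normal course when amine is in excess), intramolecular acylation of the 4-methoxy oxygen by the acid chloride with loss of the methyl group, and the built-in loss of a third of the acid as its ester. The fallback replaces the dimerisation by the classical cycloaddition of a ketene to an alkoxyacetylene and adds the second arm later. It sets out from 11: Et3N is added to 11 in the presence of excess 16, which should give 3-ethoxy-4-[(Pyr)methyl]cyclobut-2-en-1-one F3. Heating F3 with 20 as in step 11 should give the less crowded 2-[1-{[tert-butyl(dimethyl)silyl]oxy}-2-methylpropyl]-3,5-diethoxy-6-[(Pyr)methyl]phenol F4, whose free ring position lies para to the phenol. F4 is alkylated there by the Mannich base F1 (prepared as in the fallback to step 11), giving 2-[1-{[tert-butyl(dimethyl)silyl]oxy}-2-methylpropyl]-3,5-diethoxy-4-[(6-ethyl-4-hydroxy-5-methyl-2-oxo-2H-pyran-3-yl)methyl]-6-[(Pyr)methyl]phenol F5. TBAF with AcOH then gives 3,5-diethoxy-4-[(6-ethyl-4-hydroxy-5-methyl-2-oxo-2H-pyran-3-yl)methyl]-2-(1-hydroxy-2-methylpropyl)-6-[(Pyr)methyl]phenol F6, and MnO2 gives 1-{2,4-diethoxy-3-[(6-ethyl-4-hydroxy-5-methyl-2-oxo-2H-pyran-3-yl)methyl]-6-hydroxy-5-[(Pyr)methyl]phenyl}-2-methylpropan-1-one F7. BBr3 cleaves the two ethyl ethers and the one methyl ether of F7, and the fallback comes back to the route at 28.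

Step 14. The most likely failures are incomplete cleavage of the aryl methyl ether flanked by both arms, and acid-induced ionisation of the ArCH2–pyrone bonds (retro-Friedel–Crafts scrambling of the arms) once ring B is a free phloroglucinol. The fallback stages the cleavage and moves most of it to a nucleophilic, non-acidic mechanism. It sets out from 27: BCl3 at −78 → 0 °C should remove only the ethyl group held in the chelate with the ketone, giving 1-{2,6-dihydroxy-4-methoxy-3,5-bis[(Pyr)methyl]phenyl}-2-methylpropan-1-one F8. Sodium ethanethiolate in DMF at 90 °C then removes the three remaining methyl groups by SN2 (two vinylogous esters and an anisole para to the ketone), and the fallback comes back to the route at 28.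

Step 13 (with step 12). The most likely failures are ionisation of the ortho-hydroxybenzylic alcohol to an ortho-quinone methide on the oxidant or on silica, and oxidation of the electron-rich phenol itself. The fallback caps the phenol before the carbinol is freed. It sets out from 25: Me2SO4 with K2CO3 should give tert-butyl(1-{2-ethoxy-4,6-dimethoxy-3,5-bis[(Pyr)methyl]phenyl}-2-methylpropoxy)dimethylsilane F9, TBAF then gives 1-{2-ethoxy-4,6-dimethoxy-3,5-bis[(Pyr)methyl]phenyl}-2-methylpropan-1-ol F10, and Dess–Martin periodinane gives 1-{2-ethoxy-4,6-dimethoxy-3,5-bis[(Pyr)methyl]phenyl}-2-methylpropan-1-one F11. BBr3 cleaves the four methyl ethers and the one ethyl ether of F11, and the fallback comes back to the route at 28.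

Step 5. The most likely failures are slow oxidative addition at the electron-rich, doubly flanked C3–Br bond, and protonolysis or β-hydride loss of the alkylzinc before coupling. The fallback forms the same bond with an alkene partner. It sets out from 6: a Heck reaction with tert-butyl acrylate (Pd(OAc)2, tri(o-tolyl)phosphine, Et3N, DMF, 100 °C) should give tert-butyl (2E)-3-(Pyr)prop-2-enoate F12. Hydrogenation of the disubstituted alkene (H2, Pd/C, EtOAc) should leave the tetrasubstituted ring double bonds untouched, and the fallback comes back to the route at 9.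

## Further compounds

F1 | step 11 | 3-[(dimethylamino)methyl]-6-ethyl-4-hydroxy-5-methyl-2H-pyran-2-one | CCc1oc(=O)c(CN(C)C)c(O)c1C
F2 | step 11 | 2-methyl-1-(2,4,6-trihydroxyphenyl)propan-1-one | CC(C)C(=O)c1c(O)cc(O)cc1O
F3 | step 7 | 3-ethoxy-4-[(Pyr)methyl]cyclobut-2-en-1-one (racemate) | CCOC1=CC(=O)[C@@H]1Cc1c(OC)c(C)c(CC)oc1=O
F4 | step 7 | 2-[1-{[tert-butyl(dimethyl)silyl]oxy}-2-methylpropyl]-3,5-diethoxy-6-[(Pyr)methyl]phenol (racemate) | CC(C)[C@@H](O[Si](C)(C)C(C)(C)C)c1c(O)c(Cc2c(OC)c(C)c(CC)oc2=O)c(OCC)cc1OCC
F5 | step 7 | 2-[1-{[tert-butyl(dimethyl)silyl]oxy}-2-methylpropyl]-3,5-diethoxy-4-[(6-ethyl-4-hydroxy-5-methyl-2-oxo-2H-pyran-3-yl)methyl]-6-[(Pyr)methyl]phenol (racemate) | CC(C)[C@@H](O[Si](C)(C)C(C)(C)C)c1c(O)c(Cc2c(OC)c(C)c(CC)oc2=O)c(OCC)c(Cc2c(O)c(C)c(CC)oc2=O)c1OCC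
F6 | step 7 | 3,5-diethoxy-4-[(6-ethyl-4-hydroxy-5-methyl-2-oxo-2H-pyran-3-yl)methyl]-2-(1-hydroxy-2-methylpropyl)-6-[(Pyr)methyl]phenol (racemate) | CC(C)[C@@H](O)c1c(O)c(Cc2c(OC)c(C)c(CC)oc2=O)c(OCC)c(Cc2c(O)c(C)c(CC)oc2=O)c1OCC
F7 | step 7 | 1-{2,4-diethoxy-3-[(6-ethyl-4-hydroxy-5-methyl-2-oxo-2H-pyran-3-yl)methyl]-6-hydroxy-5-[(Pyr)methyl]phenyl}-2-methylpropan-1-one | CC(C)C(=O)c1c(O)c(Cc2c(OC)c(C)c(CC)oc2=O)c(OCC)c(Cc2c(O)c(C)c(CC)oc2=O)c1OCC
F8 | step 14 | 1-{2,6-dihydroxy-4-methoxy-3,5-bis[(Pyr)methyl]phenyl}-2-methylpropan-1-one | CC(C)C(=O)c1c(O)c(Cc2c(OC)c(C)c(CC)oc2=O)c(OC)c(Cc2c(OC)c(C)c(CC)oc2=O)c1O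
F9 | step 13 | tert-butyl(1-{2-ethoxy-4,6-dimethoxy-3,5-bis[(Pyr)methyl]phenyl}-2-methylpropoxy)dimethylsilane (racemate) | CC(C)[C@@H](O[Si](C)(C)C(C)(C)C)c1c(OC)c(Cc2c(OC)c(C)c(CC)oc2=O)c(OC)c(Cc2c(OC)c(C)c(CC)oc2=O)c1OCC
F10 | step 13 | 1-{2-ethoxy-4,6-dimethoxy-3,5-bis[(Pyr)methyl]phenyl}-2-methylpropan-1-ol (racemate) | CC(C)[C@@H](O)c1c(OC)c(Cc2c(OC)c(C)c(CC)oc2=O)c(OC)c(Cc2c(OC)c(C)c(CC)oc2=O)c1OCC
F11 | step 13 | 1-{2-ethoxy-4,6-dimethoxy-3,5-bis[(Pyr)methyl]phenyl}-2-methylpropan-1-one | CC(C)C(=O)c1c(OC)c(Cc2c(OC)c(C)c(CC)oc2=O)c(OC)c(Cc2c(OC)c(C)c(CC)oc2=O)c1OCC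
F12 | step 5 | tert-butyl (2E)-3-(6-ethyl-4-methoxy-5-methyl-2-oxo-2H-pyran-3-yl)prop-2-enoate | CCc1oc(=O)c(/C=C/C(=O)OC(C)(C)C)c(OC)c1C
A1 | alternative 1 | bis[(2R,3R)-1-methoxy-2-methyl-1-oxopentan-3-yl] 3,3'-[2,4,6-trimethoxy-5-(2-methylpropanoyl)-1,3-phenylene]dipropanoate (one diastereomer drawn) | CC(C)C(=O)c1c(OC)c(CCC(=O)O[C@H](CC)[C@@H](C)C(=O)OC)c(OC)c(CCC(=O)O[C@H](CC)[C@@H](C)C(=O)OC)c1OC
A2 | alternative 1 | 3,3'-{[2,4,6-trimethoxy-5-(2-methylpropanoyl)-1,3-phenylene]bis(methylene)}bis[(5R,6R)-6-ethyl-4-hydroxy-5-methyl-5,6-dihydro-2H-pyran-2-one] | CC(C)C(=O)c1c(OC)c(CC2=C(O)[C@H](C)[C@@H](CC)OC2=O)c(OC)c(CC2=C(O)[C@H](C)[C@@H](CC)OC2=O)c1OC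
A3 | alternative 2 | 1-(3,5-dibromo-2,4,6-trimethoxyphenyl)-2-methylpropan-1-one | CC(C)C(=O)c1c(OC)c(Br)c(OC)c(Br)c1OC
A4 | alternative 2 | 3-(chloromethyl)-6-ethyl-4-methoxy-5-methyl-2H-pyran-2-one | CCc1oc(=O)c(CCl)c(OC)c1C
A5 | alternative 2 | [(6-ethyl-4-methoxy-5-methyl-2-oxo-2H-pyran-3-yl)methyl]zinc chloride | CCc1oc(=O)c(C[Zn]Cl)c(OC)c1C
A6 | alternative 2 | 3,3'-{[2,4,6-trimethoxy-5-(2-methylpropanoyl)-1,3-phenylene]bis(methylene)}bis(6-ethyl-4-methoxy-5-methyl-2H-pyran-2-one) | CC(C)C(=O)c1c(OC)c(Cc2c(OC)c(C)c(CC)oc2=O)c(OC)c(Cc2c(OC)c(C)c(CC)oc2=O)c1OC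
A7 | alternative 3 | 2,2'-{[2,4,6-trimethoxy-5-(2-methylpropanoyl)-1,3-phenylene]bis(methylene)}dipropanedioyl tetrachloride | CC(C)C(=O)c1c(OC)c(CC(C(=O)Cl)C(=O)Cl)c(OC)c(CC(C(=O)Cl)C(=O)Cl)c1OC
A8 | alternative 3 | 3,3'-{[2,4,6-trimethoxy-5-(2-methylpropanoyl)-1,3-phenylene]bis(methylene)}bis(6-ethyl-4-hydroxy-5-methyl-2H-pyran-2-one) | CC(C)C(=O)c1c(OC)c(Cc2c(O)c(C)c(CC)oc2=O)c(OC)c(Cc2c(O)c(C)c(CC)oc2=O)c1OC
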